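## The problem

Atom labels used throughout: C10 is the quaternary ring carbon (C14 methyl, C1=C2 vinyl), C5 carries C4(=C3H2)–C15H2OH, C6 the free hydroxyl, C7 and C8 the lactone fusion (C11=C13H2 on C7, C12=O, ring oxygen O8 on C8), and C9 the isobutyrate; TBS = tert-butyldimethylsilyl.

The target is a cyclohexane substituted on every ring carbon and cis-fused at C7–C8 to an α-methylene-γ-butyrolactone. It has six contiguous stereocentres, one of them the all-carbon quaternary C10 between the oxygenated C9 and the branched C5. If the ring is closed late, C5, C6, C9 and C10 must be set in an open chain by reagent control. C5/C6 is an aldol pattern, and C9/C10 is an allylation pattern in which the alkene geometry ties C10 to C9. C7 and C8 can then be left to the ring closure, where the four existing centres choose the chair. The methylene lactone is a Michael acceptor and does not tolerate base, nucleophiles or enolate chemistry, and the secondary isobutyrate can hydrolyse or migrate. The three terminal alkenes rule out hydrogenolysis, ozonolysis and electrophilic halogen, and C5–H is allylic and acidic whenever C10 is a carbonyl. The cis C7–C8 junction, with C11(=C13) on C7 and the ester oxygen on C8, is what γ-addition of a 2-(metallomethyl)acrylate to an aldehyde leaves behind, so carbocycle, lactone and methylene can be formed together from an open chain.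

## Retrosynthesis

**34 ⇒ 33.** Only the two O–Si bonds are cut. O6 and O15 must be masked during ring closure, and two silyl ethers of the same kind fall together under buffered fluoride, which the methylene lactone and the isobutyrate of 34 tolerate. The forward step only has to avoid base.

**33 ⇒ 30.** C7–C8 and O8–C12 are cut, giving the open-chain formyl (Z)-2-(bromomethyl)enoate 30. Cuts at C5–C6 or C6–C7 either leave the methylene to be added later or rely on electron transfer. This cut removes both rings, two stereocentres and the exocyclic methylene at once. The forward reaction must make the allylmetal in the presence of two esters and an aldehyde, give the cis junction, and choose the right face.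

**30 ⇒ 28 ⇒ 27 ⇒ 25 + 26.** The C8 aldehyde of 30 is held until the last moment as a dioxolane carbon in 28 and is released by glycol cleavage with loss of one carbon. The bromomethyl enoate of 28 is the allylic transposition product of hydroxy acrylate 27, which is cut at C7–C11 into aldehyde 25 and methyl propiolate 26. An olefination of 25 would need a separate functionalisation of C13. The forward steps must be non-basic at the α-silyloxy aldehyde and give the (Z) enoate.

**25 ⇒ 23 ⇒ 22 ⇒ 20 + 21.** After functional-group adjustment (aldehyde 25 from acetal 23, ester 23 from alcohol 22), C9–C10 is cut. Alcohol 22 is the adduct of the γ,γ-disubstituted allylboronate 20 and glyceraldehyde acetonide 21. A cut at C10–C5 would need a tertiary carbanion or a sigmatropic shift steered by remote centres. This cut makes the quaternary carbon from a trisubstituted alkene, delivers the vinyl group, and lets the aldehyde's own stereocentre (the later C8, destroyed in the end) fix C9. The forward reaction needs pure (E) geometry in 20 and a closed transition state.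

**20 ⇒ 19 ⇒ 18 ⇒ 17 ⇒ 16 ⇒ 15 ⇒ 13 + 14.** Boronate 20 goes back through acetate 19 and alcohol 18 to the (E)-enoate 17. A carbonyl olefination would pass through a methyl ketone whose C5–H is α-keto, allylic and β to a silyloxy group. Instead, 17 is traced to the (Z)-enol phosphate 16 of β-keto ester 15, the Claisen product of Weinreb amide 13 and ethyl acetate 14 (C1–C10 bond). The alkene geometry then depends on enolate chelation and a stereospecific methyl-for-phosphate exchange.

**13 ⇒ 12 ⇒ 11 ⇒ 8 + 9.** C5–C6 is cut as an aldol with C10 as the acyl carbon, leading to imide 8 and dimethoxyacetaldehyde 9. With C10 as the carbonyl the required relationship is syn, the reliable auxiliary mode. With C4 as the carbonyl an anti-aldol of a hindered substrate would be needed. The precursors are a chiral acyl imide and a two-carbon aldehyde that already carries C7 at the aldehyde oxidation level. The forward reaction must occur at the α-carbon of the β,γ-unsaturated enolate.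

**8 ⇒ 5 + 6; 5 ⇒ 4 ⇒ 3 ⇒ 1.** The N–C10 bond is cut to acid 5 and oxazolidinone 6. Acid 5 already holds C5, C4, C3 and C15 with O15 in place and comes via 4 and 3 from itaconate half ester 1. This avoids a later allylic oxidation next to C5. The forward sequence needs a chemoselective reduction of the conjugated acid of 1 and silylation before the hydroxy ester 3 can lactonise.

## Roads not taken

**Alternative 1:** The ring is bought as enone A2 and only C4–C5 and C1–C10 are made. The alkenylmagnesium reagent A3 with CuBr·SMe2 (monovalent copper) adds to C5 anti to the C6 silyloxy group, and the enolate is hydroxymethylated at C10 by formaldehyde A4 to give ketone A1.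
- *Merits:* three contiguous centres (C5, C6, C10) arise from one in a single flask. Up to this point it is clearly shorter than the fifteen steps the chosen plan spends on its acyclic tetrad.
- *Weak points:* C7 and C8 of A1 are bare methylenes. The cis lactone, its oxygen and the exocyclic methylene must be grafted onto a CH2–CH2 unit next to the C9 ketone, with C7, C8 and C9 all left to substrate control and the methylene added by enolate chemistry. A1 is a β-hydroxy ketone with a quaternary α-carbon and can lose A4 by retro-aldol. A3 is a β-silyloxy vinylmetal prone to silyl migration.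
- *Comparison:* the chosen plan pays at the front and wins at the back, because 30 → 33 creates in one step what Alternative 1 needs a long, weakly controlled sequence for.

**Alternative 2:** C5–C6 is cut. Under Me2AlCl the C6 aldehyde of the open-chain lactone A6 is attacked by C5 of the (Z)-trisubstituted C5=C4 alkene while a C3 hydrogen moves to oxygen. This closes the carbocycle, creates the C4=C3 methylene and gives hydroxy lactone A5.
- *Merits:* a six-membered carbonyl-ene closure of the isopulegol kind sets C5 and C6 trans-diequatorial from the chair. O6 emerges free, so one protecting group is saved, and the hydroxymethylvinyl unit is made in the step. In these respects it is at least as good as the chosen plan.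
- *Weak points:* A5 lacks C13, so the methylene must be added by lactone enolate chemistry in the presence of the isobutyrate. A6 needs a stereodefined trisubstituted alkene directly on the quaternary C10 and already contains C7 and C8, which must be set in the open chain. The ene step must take hydrogen from the C3 methyl and not from the C15 methylene. C7, α to the aldehyde, can epimerise under the Lewis acid.
- *Comparison:* the chosen plan needs a silyl group on O6 and a longer route to its stereotetrad. Against that it delivers ring, lactone and methylene together and never touches the lactone with base.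

**Alternative 3:** C6–C7 is cut. SmI2 (divalent samarium) reduces the C6 aldehyde of butenolide aldehyde A8 to a ketyl that adds 6-exo to C7, and the C11 radical or enolate expels phenylthiolate to give A7, the 15-silyl ether of 34.
- *Merits:* ring and methylene appear together and one deprotection ends the synthesis, as in the chosen plan. The cis fusion is guaranteed because C8 is already a stereocentre of the butenolide. O6 needs no protecting group, so protecting-group economy is better.
- *Weak points:* the aldehyde of A8 sits on C5, which is allylic and α to the carbonyl, so the centre that must steer the closure is the most epimerisable one. The electron-poor thiomethyl butenolide competes with the aldehyde for the reductant (loss of thiolate or cleavage of the C8–O bond before cyclisation). The C6 configuration depends on ketyl geometry. A8 still needs the same open-chain C5–C10–C9–C8 array.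
- *Comparison:* the chosen plan carries a second silyl ether and sets C6 earlier with an auxiliary. Against that its ring closure uses two-electron organochromium chemistry that ignores enoates and esters, and its aldehyde has the quaternary C10 as the neighbour of its α-carbon.

Key step: step 20

Remark: 1 and 21 are taken as catalogue compounds; 21 is redistilled before use, and 9, sold as an aqueous solution, is dehydrated and distilled.

Step 1
Reactants: 1 4-methyl hydrogen itaconate (4-methoxy-2-methylidene-4-oxobutanoic acid)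
Product: 3 methyl 3-(hydroxymethyl)but-3-enoate, via mixed ethyl carbonic anhydride 2 (not isolated)
Conditions: ClCO2Et, Et3N, THF, −10 °C; then NaBH4, H2O, 0 °C
Reagents that add atoms: none
Why: Reduction of a carboxylic acid through its mixed carbonic anhydride; borohydride attacks only the activated acyl carbon, so the methyl ester and the alkene should remain, as known for 2-substituted acrylic acids.

Step 2
Reactants: 3 methyl 3-(hydroxymethyl)but-3-enoate
Product: 4 methyl 3-[(tert-butyldimethylsilyloxy)methyl]but-3-enoate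
Conditions: TBSCl, imidazole, CH2Cl2, 0 → 25 °C
Reagents that add atoms: tert-butyldimethylsilyl chloride, CC(C)(C)[Si](C)(C)Cl
Why: Standard silylation of a primary alcohol, done at once because the γ-hydroxy ester can lactonise; this puts the O15 protecting group of the final precursor in place.

Step 3
Reactants: 4 methyl 3-[(tert-butyldimethylsilyloxy)methyl]but-3-enoate
Product: 5 3-[(tert-butyldimethylsilyloxy)methyl]but-3-enoic acid
Conditions: LiOH, THF/H2O, 0 °C; then aq. NaHSO4 to pH 4
Reagents that add atoms: lithium hydroxide, [Li+].[OH-]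
Why: Saponification at 0 °C; the carboxylate resists further enolisation, so the β,γ-alkene should not move into conjugation, and the primary silyl ether tolerates LiOH and brief pH 4.

Step 4
Reactants: 5 3-[(tert-butyldimethylsilyloxy)methyl]but-3-enoic acid; 6 (R)-4-benzyl-1,3-oxazolidin-2-one
Product: 8 (R)-4-benzyl-3-{3-[(TBSO)methyl]but-3-enoyl}-1,3-oxazolidin-2-one, via mixed pivalic anhydride 7 (not isolated)
Conditions: 5, t-BuCOCl, Et3N, THF, −78 → 0 °C; then 6/n-BuLi (THF, −78 °C), −78 → 0 °C
Reagents that add atoms: none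
Why: Standard N-acylation of a lithiated oxazolidinone by a mixed pivalic anhydride; the nucleophile attacks the less hindered acyl carbon, and the low temperature limits isomerisation of the β,γ-unsaturated acyl group.

Step 5
Reactants: 8 (R)-4-benzyl-3-{3-[(TBSO)methyl]but-3-enoyl}-1,3-oxazolidin-2-one; 9 2,2-dimethoxyacetaldehyde
Product: 11 (R)-4-benzyl-3-[(2R,3R)-3-hydroxy-4,4-dimethoxy-2-(3-TBSO-prop-1-en-2-yl)butanoyl]-1,3-oxazolidin-2-one, via dibutylboron dienolate 10 (not isolated)
Conditions: Bu2BOTf, Et3N, CH2Cl2, −78 → 0 °C; 9, −78 → 0 °C; H2O2, MeOH, pH 7 buffer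
Reagents that add atoms: none
Why: Evans syn-aldol: the (Z)-boron enolate 10 reacts at its α-carbon (known for butenoyl imides) through a closed chair in which the (R)-benzyl group shields one face, setting C5 and C6 together with the syn relationship (C4 branch and hydroxyl) that the target requires; the α,α-dialkoxy aldehyde is a reactive, non-enolising acceptor.

Step 6
Reactants: 11 (R)-4-benzyl-3-[(2R,3R)-3-hydroxy-4,4-dimethoxy-2-(3-TBSO-prop-1-en-2-yl)butanoyl]-1,3-oxazolidin-2-one
Product: 12 (2R,3R)-3-hydroxy-N,4,4-trimethoxy-N-methyl-2-(3-TBSO-prop-1-en-2-yl)butanamide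
Conditions: MeNHOMe·HCl, AlMe3, THF, −20 → 0 °C
Reagents that add atoms: N,O-dimethylhydroxylamine hydrochloride, CNOC.Cl
Why: Aluminium amide transamination of a β-hydroxy imide to the Weinreb amide, assisted by the free hydroxyl; it is not basic enough to epimerise C5, and the auxiliary 6 is recovered.

Step 7
Reactants: 12 (2R,3R)-3-hydroxy-N,4,4-trimethoxy-N-methyl-2-(3-TBSO-prop-1-en-2-yl)butanamide
Product: 13 (2R,3R)-3-TBSO-N,4,4-trimethoxy-N-methyl-2-(3-TBSO-prop-1-en-2-yl)butanamide
Conditions: TBSOTf, 2,6-lutidine, CH2Cl2, −78 °C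
Reagents that add atoms: tert-butyldimethylsilyl trifluoromethanesulfonate, CC(C)(C)[Si](C)(C)OS(=O)(=O)C(F)(F)F
Why: Silylation of the hindered secondary alcohol with the silyl triflate; at −78 °C the bulky triflate should not ionise the α-oxygenated dimethyl acetal.

Step 8
Reactants: 13 (2R,3R)-3-TBSO-N,4,4-trimethoxy-N-methyl-2-(3-TBSO-prop-1-en-2-yl)butanamide; 14 ethyl acetate
Product: 15 ethyl (4R,5R)-5-TBSO-6,6-dimethoxy-3-oxo-4-(3-TBSO-prop-1-en-2-yl)hexanoate
Conditions: 14, LiN(i-Pr)2, THF, −78 °C; 13, −78 → −40 °C; aq. NH4Cl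
Reagents that add atoms: none
Why: Claisen-type acylation of the lithium enolate of ethyl acetate by a Weinreb amide; the chelated tetrahedral adduct survives until the quench and the β-keto ester is released as its stabilised enolate, so C5 is never the α-carbon of a free ketone under base.

Step 9
Reactants: 15 ethyl (4R,5R)-5-TBSO-6,6-dimethoxy-3-oxo-4-(3-TBSO-prop-1-en-2-yl)hexanoate
Product: 16 ethyl (2Z,4R,5R)-3-(diethoxyphosphoryloxy)-5-TBSO-6,6-dimethoxy-4-(3-TBSO-prop-1-en-2-yl)hex-2-enoate
Conditions: NaH, Et2O, 0 °C; ClP(O)(OEt)2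
Reagents that add atoms: diethyl chlorophosphate, CCOP(=O)(Cl)OCC
Why: O-Phosphorylation of the sodium enolate of a β-keto ester; sodium chelated between the two oxygens gives the (Z)-enol phosphate, and only the doubly activated C1 position is deprotonated.

Step 10
Reactants: 16 ethyl (2Z,4R,5R)-3-(diethoxyphosphoryloxy)-5-TBSO-6,6-dimethoxy-4-(3-TBSO-prop-1-en-2-yl)hex-2-enoate
Product: 17 ethyl (2E,4R,5R)-5-TBSO-6,6-dimethoxy-3-methyl-4-(3-TBSO-prop-1-en-2-yl)hex-2-enoate
Conditions: Me2CuLi (from MeLi, CuI), Et2O, −78 → −45 °C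
Reagents that add atoms: lithium dimethylcuprate, [Li+].C[Cu-]C
Why: Addition–elimination of the Gilman reagent on a β-phosphoryloxy enoate with retention of geometry, a known stereospecific route to trisubstituted β-methyl enoates; this fixes the C10=C1 geometry (C5 trans to C2), and the low temperature prevents a second conjugate addition.

Step 11
Reactants: 17 ethyl (2E,4R,5R)-5-TBSO-6,6-dimethoxy-3-methyl-4-(3-TBSO-prop-1-en-2-yl)hex-2-enoate
Product: 18 (2E,4R,5R)-5-TBSO-6,6-dimethoxy-3-methyl-4-(3-TBSO-prop-1-en-2-yl)hex-2-en-1-ol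
Conditions: i-Bu2AlH, CH2Cl2, −78 °C; aq. KNaC4H4O6
Reagents that add atoms: none
Why: 1,2-Reduction of an enoate to the allylic alcohol; silyl ethers, the acetal and the alkene geometry are unaffected.

Step 12
Reactants: 18 (2E,4R,5R)-5-TBSO-6,6-dimethoxy-3-methyl-4-(3-TBSO-prop-1-en-2-yl)hex-2-en-1-ol
Product: 19 (2E,4R,5R)-5-TBSO-6,6-dimethoxy-3-methyl-4-(3-TBSO-prop-1-en-2-yl)hex-2-en-1-yl acetate
Conditions: Ac2O, pyridine, DMAP (cat.), CH2Cl2, 0 °C
Reagents that add atoms: acetic anhydride, CC(=O)OC(C)=O
Why: Routine acetylation that provides the leaving group for the palladium step under neutral conditions.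

Step 13
Reactants: 19 (2E,4R,5R)-5-TBSO-6,6-dimethoxy-3-methyl-4-(3-TBSO-prop-1-en-2-yl)hex-2-en-1-yl acetate
Product: 20 2-[(2E,4R,5R)-5-TBSO-6,6-dimethoxy-3-methyl-4-(3-TBSO-prop-1-en-2-yl)hex-2-en-1-yl]-4,4,5,5-tetramethyl-1,3,2-dioxaborolane
Conditions: B2pin2, Pd(dba)2 (5 mol %), DMSO, 50 °C
Reagents that add atoms: bis(pinacolato)diboron, CC1(C)OB(OC1(C)C)B1OC(C)(C)C(C)(C)O1
Why: Known borylation of allylic acetates with zerovalent palladium: the allylpalladium intermediate is borylated at its primary terminus, and syn/anti exchange at the fully substituted terminus is slow, so the (E) geometry should be kept under base-free conditions.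

Step 14
Reactants: 20 2-[(2E,4R,5R)-5-TBSO-6,6-dimethoxy-3-methyl-4-(3-TBSO-prop-1-en-2-yl)hex-2-en-1-yl]-4,4,5,5-tetramethyl-1,3,2-dioxaborolane; 21 (S)-2,2-dimethyl-1,3-dioxolane-4-carbaldehyde
Product: 22 (1R,2S,3S,4R)-4-TBSO-1-[(4S)-2,2-dimethyl-1,3-dioxolan-4-yl]-2-ethenyl-5,5-dimethoxy-2-methyl-3-(3-TBSO-prop-1-en-2-yl)pentan-1-ol
Conditions: toluene (2 M), 25 → 45 °C; aq. NaHCO3
Reagents that add atoms: none
Why: Allylboration through a Zimmerman–Traxler chair: γ-attack makes the quaternary C10 with its vinyl group, and the (E) geometry places C5 anti and the methyl syn to the new hydroxyl, which ties C10 to C9; the aldehyde is attacked on its Felkin–Anh (anti) face, the strongly preferred mode for glyceraldehyde acetonide with allylboronates bearing a cis γ-substituent, which sets C9 as R and hence C10 as S.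

Step 15
Reactants: 22 (1R,2S,3S,4R)-4-TBSO-1-[(4S)-2,2-dimethyl-1,3-dioxolan-4-yl]-2-ethenyl-5,5-dimethoxy-2-methyl-3-(3-TBSO-prop-1-en-2-yl)pentan-1-ol
Product: 23 (1R,2S,3S,4R)-4-TBSO-1-[(4S)-2,2-dimethyl-1,3-dioxolan-4-yl]-2-ethenyl-5,5-dimethoxy-2-methyl-3-(3-TBSO-prop-1-en-2-yl)pentyl 2-methylpropanoate
Conditions: (i-PrCO)2O, Et3N, DMAP, CH2Cl2, 25 °C
Reagents that add atoms: 2-methylpropanoic anhydride, CC(C)C(=O)OC(=O)C(C)C
Why: DMAP-catalysed acylation of a hindered secondary alcohol; no free hydroxyl is nearby, so the ester cannot migrate.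

Step 16
Reactants: 23 (1R,2S,3S,4R)-4-TBSO-1-[(4S)-2,2-dimethyl-1,3-dioxolan-4-yl]-2-ethenyl-5,5-dimethoxy-2-methyl-3-(3-TBSO-prop-1-en-2-yl)pentyl 2-methylpropanoate
Product: 25 (1R,2S,3S,4R)-4-TBSO-1-[(4S)-2,2-dimethyl-1,3-dioxolan-4-yl]-2-ethenyl-2-methyl-5-oxo-3-(3-TBSO-prop-1-en-2-yl)pentyl 2-methylpropanoate, via collidinium N,O-acetal triflate 24 (not isolated)
Conditions: TESOTf, 2,4,6-collidine, CH2Cl2, 0 °C; then H2O
Reagents that add atoms: water, O
Why: Silyl triflate–pyridine base cleavage of an aldehyde dimethyl acetal through the pyridinium salt 24; the method is known to spare ketals such as the acetonide and TBS ethers, and the near-neutral hydrolysis should not epimerise C6.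

Step 17
Reactants: 25 (1R,2S,3S,4R)-4-TBSO-1-[(4S)-2,2-dimethyl-1,3-dioxolan-4-yl]-2-ethenyl-2-methyl-5-oxo-3-(3-TBSO-prop-1-en-2-yl)pentyl 2-methylpropanoate; 26 methyl prop-2-ynoate
Product: 27 methyl (4R,5S,6S,7R)-4-TBSO-7-[(4S)-2,2-dimethyl-1,3-dioxolan-4-yl]-6-ethenyl-3-hydroxy-6-methyl-2-methylidene-7-(2-methylpropanoyloxy)-5-(3-TBSO-prop-1-en-2-yl)heptanoate (both C3 epimers)
Conditions: 26, i-Bu2AlH, N-methylmorpholine N-oxide, THF, 0 °C; then 25, 0 → 25 °C
Reagents that add atoms: none
Why: Hydroalumination of the propiolate gives an α-(methoxycarbonyl)vinylalane that adds to aldehydes to give Morita–Baylis–Hillman-type adducts where the amine-catalysed reaction is too slow; it is non-basic, so C6 should hold, and the new C7 carbinol centre need not be controlled because it is lost in step 18.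

Step 18
Reactants: 27 methyl (4R,5S,6S,7R)-4-TBSO-7-[(4S)-2,2-dimethyl-1,3-dioxolan-4-yl]-6-ethenyl-3-hydroxy-6-methyl-2-methylidene-7-(2-methylpropanoyloxy)-5-(3-TBSO-prop-1-en-2-yl)heptanoate
Product: 28 methyl (2Z,4S,5S,6S,7R)-2-(bromomethyl)-4-TBSO-7-[(4S)-2,2-dimethyl-1,3-dioxolan-4-yl]-6-ethenyl-6-methyl-7-(2-methylpropanoyloxy)-5-(3-TBSO-prop-1-en-2-yl)hept-2-enoate
Conditions: NBS, Me2S, CH2Cl2, 0 → 25 °C
Reagents that add atoms: N-bromosuccinimide, O=C1CCC(=O)N1Br
Why: Corey–Kim-type activation of the Baylis–Hillman alcohol followed by SN2′ attack of bromide at C13; the conjugated enoate forms as the favoured (Z) isomer with C6 trans to the ester, the usual outcome for 2-(bromomethyl)alk-2-enoates, and NBS is bound to the sulfide before it meets the other alkenes.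

Step 19
Reactants: 28 methyl (2Z,4S,5S,6S,7R)-2-(bromomethyl)-4-TBSO-7-[(4S)-2,2-dimethyl-1,3-dioxolan-4-yl]-6-ethenyl-6-methyl-7-(2-methylpropanoyloxy)-5-(3-TBSO-prop-1-en-2-yl)hept-2-enoate
Product: 30 methyl (2Z,4S,5S,6S,7R)-2-(bromomethyl)-4-TBSO-6-ethenyl-6-methyl-7-(2-methylpropanoyloxy)-8-oxo-5-(3-TBSO-prop-1-en-2-yl)oct-2-enoate, via diol 29 (not isolated)
Conditions: H5IO6, EtOAc, 25 °C
Reagents that add atoms: none
Why: Periodic acid in ethyl acetate is known to convert terminal isopropylidene acetals directly into aldehydes: the diol 29 is cleaved as it forms, which leaves little time for isobutyryl migration from O9; 30 is used crude because the α-acyloxy aldehyde can epimerise at C9.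

Step 20
Reactants: 30 methyl (2Z,4S,5S,6S,7R)-2-(bromomethyl)-4-TBSO-6-ethenyl-6-methyl-7-(2-methylpropanoyloxy)-8-oxo-5-(3-TBSO-prop-1-en-2-yl)oct-2-enoate
Product: 33 (3aR,4R,5S,6S,7R,7aS)-4-TBSO-6-ethenyl-6-methyl-3-methylidene-2-oxo-5-(3-TBSO-prop-1-en-2-yl)octahydro-1-benzofuran-7-yl 2-methylpropanoate, via allylchromium dichloride 31 (not isolated), via chromium alkoxide 32 (not isolated)
Conditions: CrCl2 (6 equiv), THF (0.005 M), 25 °C; aq. NH4Cl
Reagents that add atoms: none
Why: Two equivalents of CrCl2 (divalent chromium) convert the allylic C13–Br bond into the allylchromium 31 (trivalent chromium), which does not attack esters or silyl ethers and adds only to the aldehyde. Its γ-carbon C7 attacks C8 in a chromium-bridged six-membered chair and the double bond moves to C11=C13; the closest known reaction is the chromium-mediated intramolecular Barbier (Nozaki–Hiyama–Kishi-type) cyclisation of formyl-tethered 2-(bromomethyl)alk-2-enoates to cis-fused α-methylene-γ-butyrolactones. The carbocycle closes by 6-exo-trig addition to the carbonyl, and the alkoxide 32 then closes the lactone by 5-exo-trig acyl substitution at C12 with loss of methoxide. C7 and C8 are set relative to each other by the metal-bridged chair: with the (Z)-allyl unit C6 is axial on that chair and the ring tether forces C9 equatorial, so C11 and O8 come out cis. The face is set by the forming cyclohexane, which should take the chair with the C5, C6 and C9 substituents equatorial and the C10 methyl axial. Allylic 1,3-strain between C13 and C6 keeps H6 in the alkene plane, which puts C11 equatorial and O8 axial and gives the target's configuration at C7 and C8. The step needs cis over trans fusion and one of the two cis faces, secured by the (Z) geometry from step 18 and the four existing centres. High dilution suppresses intermolecular coupling, and the neutral medium should leave C9 and the finished methylene lactone untouched.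

Step 21
Reactants: 33 (3aR,4R,5S,6S,7R,7aS)-4-TBSO-6-ethenyl-6-methyl-3-methylidene-2-oxo-5-(3-TBSO-prop-1-en-2-yl)octahydro-1-benzofuran-7-yl 2-methylpropanoate
Product: 34 (3aS,4R,5S,6S,7R,7aS)-6-ethenyl-4-hydroxy-5-(3-hydroxyprop-1-en-2-yl)-6-methyl-3-methylidene-2-oxooctahydro-1-benzofuran-7-yl 2-methylpropanoate
Conditions: HF·pyridine, pyridine, THF, 0 → 25 °C
Reagents that add atoms: none
Why: Buffered fluoride cleavage of both silyl ethers; the methylene lactone and the isobutyrate tolerate these weakly acidic conditions, and no hydroxyl is freed next to the ester, so no acyl shift is expected.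

## Compound list

1 | 4-methyl hydrogen itaconate (4-methoxy-2-methylidene-4-oxobutanoic acid) | C=C(CC(=O)OC)C(=O)O | starting material
2 | mixed ethyl carbonic anhydride of 1 | C=C(CC(=O)OC)C(=O)OC(=O)OCC | intermediate
3 | methyl 3-(hydroxymethyl)but-3-enoate | C=C(CO)CC(=O)OC | intermediate
4 | methyl 3-[(tert-butyldimethylsilyloxy)methyl]but-3-enoate | C=C(CO[Si](C)(C)C(C)(C)C)CC(=O)OC | intermediate
5 | 3-[(tert-butyldimethylsilyloxy)methyl]but-3-enoic acid | C=C(CO[Si](C)(C)C(C)(C)C)CC(=O)O | intermediate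
6 | (R)-4-benzyl-1,3-oxazolidin-2-one | O=C1N[C@H](Cc2ccccc2)CO1 | starting material
7 | mixed pivalic anhydride of 5 | C=C(CO[Si](C)(C)C(C)(C)C)CC(=O)OC(=O)C(C)(C)C | intermediate
8 | (R)-4-benzyl-3-{3-[(TBSO)methyl]but-3-enoyl}-1,3-oxazolidin-2-one | C=C(CO[Si](C)(C)C(C)(C)C)CC(=O)N1C(=O)OC[C@H]1Cc1ccccc1 | intermediate
9 | 2,2-dimethoxyacetaldehyde | COC(OC)C=O | starting material
10 | (Z)-dibutylboron dienolate of 8 | C=C(CO[Si](C)(C)C(C)(C)C)/C=C(\OB(CCCC)CCCC)N1C(=O)OC[C@H]1Cc1ccccc1 | intermediate
11 | (R)-4-benzyl-3-[(2R,3R)-3-hydroxy-4,4-dimethoxy-2-(3-TBSO-prop-1-en-2-yl)butanoyl]-1,3-oxazolidin-2-one | O=C([C@H](C(=C)CO[Si](C)(C)C(C)(C)C)[C@@H](O)C(OC)OC)N1C(=O)OC[C@H]1Cc1ccccc1 | intermediate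
12 | (2R,3R)-3-hydroxy-N,4,4-trimethoxy-N-methyl-2-(3-TBSO-prop-1-en-2-yl)butanamide | CON(C)C(=O)[C@H](C(=C)CO[Si](C)(C)C(C)(C)C)[C@@H](O)C(OC)OC | intermediate
13 | (2R,3R)-3-TBSO-N,4,4-trimethoxy-N-methyl-2-(3-TBSO-prop-1-en-2-yl)butanamide | CON(C)C(=O)[C@H](C(=C)CO[Si](C)(C)C(C)(C)C)[C@@H](O[Si](C)(C)C(C)(C)C)C(OC)OC | intermediate
14 | ethyl acetate | CCOC(C)=O | starting material
15 | ethyl (4R,5R)-5-TBSO-6,6-dimethoxy-3-oxo-4-(3-TBSO-prop-1-en-2-yl)hexanoate | CCOC(=O)CC(=O)[C@H](C(=C)CO[Si](C)(C)C(C)(C)C)[C@@H](O[Si](C)(C)C(C)(C)C)C(OC)OC | intermediate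
16 | ethyl (2Z,4R,5R)-3-(diethoxyphosphoryloxy)-5-TBSO-6,6-dimethoxy-4-(3-TBSO-prop-1-en-2-yl)hex-2-enoate | CCOC(=O)/C=C(\OP(=O)(OCC)OCC)[C@H](C(=C)CO[Si](C)(C)C(C)(C)C)[C@@H](O[Si](C)(C)C(C)(C)C)C(OC)OC | intermediate
17 | ethyl (2E,4R,5R)-5-TBSO-6,6-dimethoxy-3-methyl-4-(3-TBSO-prop-1-en-2-yl)hex-2-enoate | CCOC(=O)/C=C(\C)[C@H](C(=C)CO[Si](C)(C)C(C)(C)C)[C@@H](O[Si](C)(C)C(C)(C)C)C(OC)OC | intermediate
18 | (2E,4R,5R)-5-TBSO-6,6-dimethoxy-3-methyl-4-(3-TBSO-prop-1-en-2-yl)hex-2-en-1-ol | OC/C=C(\C)[C@H](C(=C)CO[Si](C)(C)C(C)(C)C)[C@@H](O[Si](C)(C)C(C)(C)C)C(OC)OC | intermediate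
19 | (2E,4R,5R)-5-TBSO-6,6-dimethoxy-3-methyl-4-(3-TBSO-prop-1-en-2-yl)hex-2-en-1-yl acetate | CC(=O)OC/C=C(\C)[C@H](C(=C)CO[Si](C)(C)C(C)(C)C)[C@@H](O[Si](C)(C)C(C)(C)C)C(OC)OC | intermediate
20 | 2-[(2E,4R,5R)-5-TBSO-6,6-dimethoxy-3-methyl-4-(3-TBSO-prop-1-en-2-yl)hex-2-en-1-yl]-4,4,5,5-tetramethyl-1,3,2-dioxaborolane | CC1(C)OB(C/C=C(\C)[C@H](C(=C)CO[Si](C)(C)C(C)(C)C)[C@@H](O[Si](C)(C)C(C)(C)C)C(OC)OC)OC1(C)C | intermediate
21 | (S)-2,2-dimethyl-1,3-dioxolane-4-carbaldehyde | CC1(C)OC[C@@H](C=O)O1 | starting material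
22 | (1R,2S,3S,4R)-4-TBSO-1-[(4S)-2,2-dimethyl-1,3-dioxolan-4-yl]-2-ethenyl-5,5-dimethoxy-2-methyl-3-(3-TBSO-prop-1-en-2-yl)pentan-1-ol | CC1(C)OC[C@H](O1)[C@H](O)[C@@](C)(C=C)[C@H](C(=C)CO[Si](C)(C)C(C)(C)C)[C@@H](O[Si](C)(C)C(C)(C)C)C(OC)OC | intermediate
23 | 2-methylpropanoate of 22 | CC1(C)OC[C@H](O1)[C@H](OC(=O)C(C)C)[C@@](C)(C=C)[C@H](C(=C)CO[Si](C)(C)C(C)(C)C)[C@@H](O[Si](C)(C)C(C)(C)C)C(OC)OC | intermediate
24 | 2,4,6-trimethylpyridinium N,O-acetal triflate from 23 (C7 bears OMe and the pyridinium nitrogen; both C7 epimers) | CC1(C)OC[C@H](O1)[C@H](OC(=O)C(C)C)[C@@](C)(C=C)[C@H](C(=C)CO[Si](C)(C)C(C)(C)C)[C@@H](O[Si](C)(C)C(C)(C)C)C(OC)[n+]1c(C)cc(C)cc1C.[O-]S(=O)(=O)C(F)(F)F | intermediate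
25 | (1R,2S,3S,4R)-4-TBSO-1-[(4S)-2,2-dimethyl-1,3-dioxolan-4-yl]-2-ethenyl-2-methyl-5-oxo-3-(3-TBSO-prop-1-en-2-yl)pentyl 2-methylpropanoate | CC1(C)OC[C@H](O1)[C@H](OC(=O)C(C)C)[C@@](C)(C=C)[C@H](C(=C)CO[Si](C)(C)C(C)(C)C)[C@@H](O[Si](C)(C)C(C)(C)C)C=O | intermediate
26 | methyl prop-2-ynoate | C#CC(=O)OC | starting material
27 | methyl (4R,5S,6S,7R)-4-TBSO-7-[(4S)-2,2-dimethyl-1,3-dioxolan-4-yl]-6-ethenyl-3-hydroxy-6-methyl-2-methylidene-7-(2-methylpropanoyloxy)-5-(3-TBSO-prop-1-en-2-yl)heptanoate (both C3 epimers) | CC1(C)OC[C@H](O1)[C@H](OC(=O)C(C)C)[C@@](C)(C=C)[C@H](C(=C)CO[Si](C)(C)C(C)(C)C)[C@@H](O[Si](C)(C)C(C)(C)C)C(O)C(=C)C(=O)OC | intermediate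
28 | methyl (2Z,4S,5S,6S,7R)-2-(bromomethyl)-4-TBSO-7-[(4S)-2,2-dimethyl-1,3-dioxolan-4-yl]-6-ethenyl-6-methyl-7-(2-methylpropanoyloxy)-5-(3-TBSO-prop-1-en-2-yl)hept-2-enoate | CC1(C)OC[C@H](O1)[C@H](OC(=O)C(C)C)[C@@](C)(C=C)[C@H](C(=C)CO[Si](C)(C)C(C)(C)C)[C@@H](O[Si](C)(C)C(C)(C)C)/C=C(\CBr)C(=O)OC | intermediate
29 | methyl (2Z,4S,5S,6S,7R,8S)-2-(bromomethyl)-4-TBSO-6-ethenyl-8,9-dihydroxy-6-methyl-7-(2-methylpropanoyloxy)-5-(3-TBSO-prop-1-en-2-yl)non-2-enoate | OC[C@H](O)[C@H](OC(=O)C(C)C)[C@@](C)(C=C)[C@H](C(=C)CO[Si](C)(C)C(C)(C)C)[C@@H](O[Si](C)(C)C(C)(C)C)/C=C(\CBr)C(=O)OC | intermediate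
30 | methyl (2Z,4S,5S,6S,7R)-2-(bromomethyl)-4-TBSO-6-ethenyl-6-methyl-7-(2-methylpropanoyloxy)-8-oxo-5-(3-TBSO-prop-1-en-2-yl)oct-2-enoate | O=C[C@H](OC(=O)C(C)C)[C@@](C)(C=C)[C@H](C(=C)CO[Si](C)(C)C(C)(C)C)[C@@H](O[Si](C)(C)C(C)(C)C)/C=C(\CBr)C(=O)OC | intermediate
31 | allylchromium dichloride from 30 (C13–CrCl2 in place of C13–Br) | O=C[C@H](OC(=O)C(C)C)[C@@](C)(C=C)[C@H](C(=C)CO[Si](C)(C)C(C)(C)C)[C@@H](O[Si](C)(C)C(C)(C)C)/C=C(\C[Cr](Cl)Cl)C(=O)OC | intermediate
32 | dichlorochromium C8-alkoxide of the cyclised hydroxy ester (C7–C8 bond formed, C11=C13, methyl ester intact) | C=C[C@@]1(C)[C@H](C(=C)CO[Si](C)(C)C(C)(C)C)[C@@H](O[Si](C)(C)C(C)(C)C)[C@H](C(=C)C(=O)OC)[C@H](O[Cr](Cl)Cl)[C@@H]1OC(=O)C(C)C | intermediate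
33 | (3aR,4R,5S,6S,7R,7aS)-4-TBSO-6-ethenyl-6-methyl-3-methylidene-2-oxo-5-(3-TBSO-prop-1-en-2-yl)octahydro-1-benzofuran-7-yl 2-methylpropanoate | C=C[C@@]1(C)[C@H](C(=C)CO[Si](C)(C)C(C)(C)C)[C@@H](O[Si](C)(C)C(C)(C)C)[C@@H]2C(=C)C(=O)O[C@@H]2[C@@H]1OC(=O)C(C)C | intermediate
34 | (3aS,4R,5S,6S,7R,7aS)-6-ethenyl-4-hydroxy-5-(3-hydroxyprop-1-en-2-yl)-6-methyl-3-methylidene-2-oxooctahydro-1-benzofuran-7-yl 2-methylpropanoate | C=C[C@@]1(C)[C@H](C(=C)CO)[C@@H](O)[C@@H]2C(=C)C(=O)O[C@@H]2[C@@H]1OC(=O)C(C)C | target

## Step count and least certain steps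

Total: 21 steps. Longest linear sequence: 21 steps (1 → 34); 6, 9, 14, 21 and 26 enter as commercial reagents.

**Step 20 (key step).**
- *What may go wrong:* the allylchromium may equilibrate to its (E) isomer before it adds, which opens a path to the trans-fused lactone. Facial selectivity may erode, because the reacting chair places the chromium-bound oxygen syn-axial to the C10 methyl. The C6 silyloxy group may be lost by 1,4-elimination from the allylmetal. Intermolecular coupling may compete if dilution is insufficient. Lactonisation of the hydroxy ester may be incomplete.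
- *Fallback (Hosomi–Sakurai cyclisation, open transition state, same C7–C8 disconnection):* setting out from 28, silylation with hexamethyldisilane and Pd(dba)2 (zerovalent palladium) gives the allylsilane F1. Periodic acid as in step 19 gives the silane aldehyde F2. BF3·OEt2 at −78 °C then joins C7 to C8, and the hydroxy ester lactonises on warming with pyridinium p-toluenesulfonate, which returns to 33.

**Step 14.**
- *What may go wrong:* addition of the hindered γ,γ-disubstituted pinacol boronate may be slow, and the aldehyde may oligomerise meanwhile. The aldehyde's facial preference may be opposed by the C5/C6 centres of the reagent (mismatched pairing), which would lower selectivity at C9 and C10.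
- *Fallback (organochromium allylation in place of boron):* setting out from 18, diethyl chlorophosphate and pyridine give the allylic phosphate F3. With CrCl2 and catalytic LiI in DMPU this adds to 21 through the more reactive allylchromium (trivalent chromium), which keeps the alkene geometry in that medium and attacks the same aldehyde face, and the route is rejoined at 22.

**Step 17.**
- *What may go wrong:* the hindered α-silyloxy aldehyde may not add; residual Al–H may reduce the aldehyde; the isobutyrate may be attacked.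
- *Fallback (selenolate Michael–aldol, then oxidation):* setting out from 25, Me2AlSePh and methyl acrylate give the β-hydroxy α-(phenylselanylmethyl) ester F4. H2O2 then triggers selenoxide elimination and returns to 27.

**Step 19.**
- *What may go wrong:* the acidity of periodic acid may cleave the primary allylic silyl ether. The isobutyryl group may shift from O9 to O8 in the transient diol, which would block the cleavage.
- *Fallback (two separate, buffered operations):* setting out from 28, the acetonide is removed with catalytic CeCl3·7H2O and oxalic acid in MeCN and the diol 29 is isolated. Pb(OAc)4 with solid K2CO3 in CH2Cl2 at 0 °C then cleaves it without acid and returns to 30.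

**Step 10.**
- *What may go wrong:* substitution at the hindered β-carbon may be slow, and a second conjugate addition or reductive loss of the phosphate may compete.
- *Fallback (carbonyl olefination):* setting out from 13, MeMgBr gives the methyl ketone F5. A Horner–Wadsworth–Emmons reaction with triethyl phosphonoacetate (NaH, THF) returns to 17 after separation of the (Z) isomer. The reaction time must be kept short because C5 of F5 can epimerise.

## Further compounds

F1 | step 20 | methyl (2Z,4S,5S,6S,7R)-4-TBSO-7-[(4S)-2,2-dimethyl-1,3-dioxolan-4-yl]-6-ethenyl-6-methyl-7-(2-methylpropanoyloxy)-5-(3-TBSO-prop-1-en-2-yl)-2-[(trimethylsilyl)methyl]hept-2-enoate | CC1(C)OC[C@H](O1)[C@H](OC(=O)C(C)C)[C@@](C)(C=C)[C@H](C(=C)CO[Si](C)(C)C(C)(C)C)[C@@H](O[Si](C)(C)C(C)(C)C)/C=C(\C[Si](C)(C)C)C(=O)OC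
F2 | step 20 | methyl (2Z,4S,5S,6S,7R)-4-TBSO-6-ethenyl-6-methyl-7-(2-methylpropanoyloxy)-8-oxo-5-(3-TBSO-prop-1-en-2-yl)-2-[(trimethylsilyl)methyl]oct-2-enoate | O=C[C@H](OC(=O)C(C)C)[C@@](C)(C=C)[C@H](C(=C)CO[Si](C)(C)C(C)(C)C)[C@@H](O[Si](C)(C)C(C)(C)C)/C=C(\C[Si](C)(C)C)C(=O)OC
F3 | step 14 | (2E,4R,5R)-5-TBSO-6,6-dimethoxy-3-methyl-4-(3-TBSO-prop-1-en-2-yl)hex-2-en-1-yl diethyl phosphate | CCOP(=O)(OCC)OC/C=C(\C)[C@H](C(=C)CO[Si](C)(C)C(C)(C)C)[C@@H](O[Si](C)(C)C(C)(C)C)C(OC)OC
F4 | step 17 | methyl (4R,5S,6S,7R)-4-TBSO-7-[(4S)-2,2-dimethyl-1,3-dioxolan-4-yl]-6-ethenyl-3-hydroxy-6-methyl-7-(2-methylpropanoyloxy)-2-[(phenylselanyl)methyl]-5-(3-TBSO-prop-1-en-2-yl)heptanoate (C2 and C3 epimers) | CC1(C)OC[C@H](O1)[C@H](OC(=O)C(C)C)[C@@](C)(C=C)[C@H](C(=C)CO[Si](C)(C)C(C)(C)C)[C@@H](O[Si](C)(C)C(C)(C)C)C(O)C(C[Se]c1ccccc1)C(=O)OC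
F0 | step 19 | none | none
F5 | step 10 | (3R,4R)-4-TBSO-5,5-dimethoxy-3-(3-TBSO-prop-1-en-2-yl)pentan-2-one | CC(=O)[C@H](C(=C)CO[Si](C)(C)C(C)(C)C)[C@@H](O[Si](C)(C)C(C)(C)C)C(OC)OC
A1 | alternative 1 | 2-(hydroxymethyl)-2-methyl-3-(3-TBSO-prop-1-en-2-yl)-4-TBSO-cyclohexan-1-one with C5, C6 and C10 as in 34 | OC[C@@]1(C)[C@H](C(=C)CO[Si](C)(C)C(C)(C)C)[C@@H](O[Si](C)(C)C(C)(C)C)CCC1=O
A2 | alternative 1 | (S)-4-(tert-butyldimethylsilyloxy)-2-methylcyclohex-2-en-1-one | CC1=C[C@@H](O[Si](C)(C)C(C)(C)C)CCC1=O
A3 | alternative 1 | [3-(tert-butyldimethylsilyloxy)prop-1-en-2-yl]magnesium bromide | C=C(CO[Si](C)(C)C(C)(C)C)[Mg]Br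
A4 | alternative 1 | formaldehyde | C=O
A5 | alternative 2 | cyclised 6-hydroxy lactone lacking the exocyclic methylene, 15-TBS ether | C=C[C@@]1(C)[C@H](C(=C)CO[Si](C)(C)C(C)(C)C)[C@@H](O)[C@@H]2CC(=O)O[C@@H]2[C@@H]1OC(=O)C(C)C
A6 | alternative 2 | open-chain γ-lactone C6-aldehyde with (Z)-C5=C4 alkene (C3 methyl, C15 silyl ether) | O=C[C@@H]1CC(=O)O[C@@H]1[C@H](OC(=O)C(C)C)[C@@](C)(C=C)/C=C(/C)CO[Si](C)(C)C(C)(C)C
A7 | alternative 3 | 15-TBS ether of 34 | C=C[C@@]1(C)[C@H](C(=C)CO[Si](C)(C)C(C)(C)C)[C@@H](O)[C@@H]2C(=C)C(=O)O[C@@H]2[C@@H]1OC(=O)C(C)C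
A8 | alternative 3 | C6-aldehyde tethered to the α-(phenylthiomethyl)butenolide | O=C[C@@H](C(=C)CO[Si](C)(C)C(C)(C)C)[C@](C)(C=C)[C@@H](OC(=O)C(C)C)[C@H]1OC(=O)C(CSc2ccccc2)=C1
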